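**Plan**

1. Numbering (eudesmane): ring A = C1–C5/C10, ring B = C5–C10; C3 is CH–OH, C4 is C(CH3)–OH, C6 is CH–OBz, C7 is CH–iPr, C10 is C–CH3 (β); α is the face opposite the C10 methyl.
2. Retrosynthesis: the benzoate and a 3-O-benzyl group come off first, and the C6 alcohol goes back to the ketone and its enol ether C6=C7. Ring B is then opened at C8–C9 and C5–C10 together (retro-Diels–Alder), which also opens ring A. The chain is cut at C6–C7 (alkenyl Grignard on a Weinreb amide), C4–C5 (aldol) and C1–C2 (epoxide opening).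
3. Enabling feature: ring B is a cyclohexane with the C6 oxygen next to the branched C7, i.e. the adduct of a 2-oxy diene C5=C6(O)–C7(iPr)=C8 and the isopropenyl unit C9=C10(CH3). The four carbons C1–C4 of ring A are the tether from C5 to C10. The C4 hydroxyl is 1,3 to the C6 oxygen, so one silicon atom can hold both in a six-membered ring.
4. Forward: the open chain is built in five steps, the C4–O/C6–O pair is closed to a temporary dioxasiline (cyclic silyl dienol ether), and one thermal intramolecular Diels–Alder reaction forms rings A and B together. Desilylation, ketone reduction, benzoylation and debenzylation finish the route.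
5. Stereochemistry: C3 from methyl (R)-glycidate (chiral pool); C4 by chelation-controlled addition next to C3; C5 and C10 in the cycloaddition (C5 through the silicon ring on C4, C10 through the trans-fused transition state); C7 by axial protonation of the enol ether; C6 by hydride attack anti to the C10 methyl.

Key step: step 7

Remark: compounds 1, 2, 7 and 10 and all reagents are assumed to be commercial; bicyclic compounds are named with the numbering of line 1.

Step 1
Reactants: 1 methyl (2R)-oxirane-2-carboxylate [methyl (R)-glycidate]; 2 (2-methylprop-2-en-1-yl)magnesium chloride [methallylmagnesium chloride]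
Product: 3 methyl (2R)-2-hydroxy-5-methylhex-5-enoate
Conditions: 2 (slow addition), CuI (10 mol %), THF, −78 → −40 °C; aq. NH4Cl
Reagents that add atoms: none
Why: Copper-catalysed Grignard opening of the terminal epoxide at its CH2 carbon (SN2) leaves the chiral-pool stereocenter (future C3) untouched, and low temperature with slow addition should keep the allylic Grignard reagent off the ester.

Step 2
Reactants: 3 methyl (2R)-2-hydroxy-5-methylhex-5-enoate
Product: 4 methyl (2R)-2-(benzyloxy)-5-methylhex-5-enoate
Conditions: BnBr, Ag2O, Et2O, rt, dark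
Reagents that add atoms: benzyl bromide, BrCc1ccccc1
Why: Silver-oxide-mediated Williamson etherification is neutral enough not to epimerise the α-oxygenated ester; benzyl is chosen because it can chelate in step 4 and leaves last by hydrogenolysis.

Step 3
Reactants: 4 methyl (2R)-2-(benzyloxy)-5-methylhex-5-enoate
Product: 6 (3R)-3-(benzyloxy)-6-methylhept-6-en-2-one, via Weinreb amide 5 (not isolated)
Conditions: MeNH(OMe)·HCl, i-PrMgCl, THF, −20 °C; then MeMgBr, −20 → 0 °C; aq. NH4Cl
Reagents that add atoms: methylmagnesium bromide, C[Mg]Br; N,O-dimethylhydroxylamine hydrochloride, CNOC.Cl (its atoms stay only in 5)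
Why: One-pot ester-to-Weinreb-amide exchange by the magnesium amide followed by Grignard addition; the chelated tetrahedral adduct should prevent over-addition and enolisation of the α-stereocenter.

Step 4
Reactants: 6 (3R)-3-(benzyloxy)-6-methylhept-6-en-2-one; 7 N-methoxy-N-methylacetamide
Product: 9 (3R,4R)-4-(benzyloxy)-3-hydroxy-N-methoxy-N,3,7-trimethyloct-7-enamide, via lithium enolate 8 (not isolated)
Conditions: 7, LDA, THF, −78 °C; MgBr2·OEt2; then 6, −78 °C; aq. NH4Cl
Reagents that add atoms: none
Why: Chelation-controlled acetate-type aldol addition to an α-benzyloxy methyl ketone: magnesium bridges the carbonyl and benzyloxy oxygens and the enolate attacks the face next to the C3 hydrogen, which should give the 3,4-syn tertiary carbinol, i.e. (R) at the future C4.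

Step 5
Reactants: 9 (3R,4R)-4-(benzyloxy)-3-hydroxy-N-methoxy-N,3,7-trimethyloct-7-enamide; 10 2-bromo-3-methylbut-1-ene
Product: 12 (5R,6R)-6-(benzyloxy)-5-hydroxy-5,9-dimethyl-2-(propan-2-yl)deca-1,9-dien-3-one, via alkenyl Grignard reagent 11 (not isolated)
Conditions: 10, Mg, THF, 40 °C; then 9 (added to 3 equiv of 11), −78 → 0 °C; cold aq. NH4Cl
Reagents that add atoms: magnesium, [Mg] (stays only in 11)
Why: Alkenyl Grignard addition to a Weinreb amide: the first equivalent deprotonates the tertiary alcohol, and the chelated tetrahedral intermediate releases the α-isopropyl vinyl ketone only on work-up, which should avoid over-addition and retro-aldol cleavage.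

Step 6
Reactants: 12 (5R,6R)-6-(benzyloxy)-5-hydroxy-5,9-dimethyl-2-(propan-2-yl)deca-1,9-dien-3-one
Product: 13 (4R)-4-[(1R)-1-(benzyloxy)-4-methylpent-4-en-1-yl]-2,2-di-tert-butyl-4-methyl-6-(3-methylbut-1-en-2-yl)-4H-1,3,2-dioxasiline
Conditions: t-Bu2Si(OTf)2, Et3N, CH2Cl2, 0 °C → rt
Reagents that add atoms: di-tert-butylsilyl bis(trifluoromethanesulfonate), CC(C)(C)[Si](OS(=O)(=O)C(F)(F)F)(OS(=O)(=O)C(F)(F)F)C(C)(C)C
Why: Silylene protection of the β-hydroxy ketone: O-silylation of the tertiary alcohol and soft enolisation (silyl triflate/amine) toward C5, the only enolisable side, should close a six-membered cyclic silyl enol ether that fixes the Z enol geometry and unmasks the 2-silyloxy diene C5=C6–C7=C8.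

Step 7
Reactants: 13 (4R)-4-[(1R)-1-(benzyloxy)-4-methylpent-4-en-1-yl]-2,2-di-tert-butyl-4-methyl-6-(3-methylbut-1-en-2-yl)-4H-1,3,2-dioxasiline
Product: 14 3α-(benzyloxy)-4β,6-[(di-tert-butylsilanediyl)bis(oxy)]-5α-eudesm-6-ene (3R,4R,5S,10S)
Conditions: 1,2-dichlorobenzene (0.01 M), BHT (cat.), N,O-bis(trimethylsilyl)acetamide (cat.), sealed tube, 190 °C
Reagents that add atoms: none
Why: Thermal type-1 intramolecular Diels–Alder reaction of a 1,7,9-decatriene: the cyclic 2-silyloxy diene C5=C6(O)–C7(iPr)=C8 adds suprafacially across the isopropenyl π bond C9=C10 in one concerted, asynchronous step that forms C8–C9 and C5–C10 together, the closest known type being the thermal cyclisation of unactivated decatrienes and of 2-silyloxy-diene trienes to octalin silyl enol ethers. Ring B (C5–C10) is closed by the [4+2] itself and ring A (C1–C5/C10) in the fused mode through a chair-like four-carbon tether, and the enol ether C6=C7 that remains carries the future C6 oxygen. C5 is controlled by the dioxasiline ring, which keeps the C4–O bond in the diene plane so that the tether carbon C3 and the C4 methyl lie on opposite faces; C10 can bond only to the face that carries C3, which gives the 4β-O/5α-H arrangement. C10 is controlled by the exo-tether, methyl-endo transition state, which leads to the trans ring fusion with the C10 methyl syn to the C4 oxygen. The step needs this mode to prevail over the endo-tether (cis-fused) mode, because a C10 epimer cannot be corrected later; what should secure it is the di-tert-butylsilylene ring on the C4/C6 edge of the diene, a steric directing group under which an endo tether would have to pass. Regiochemistry is fixed by the tether length and the Z enol geometry by the six-membered silicon ring, while high dilution and an acid scavenger protect the diene at the temperature the unactivated dienophile requires.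

Step 8
Reactants: 14 3α-(benzyloxy)-4β,6-[(di-tert-butylsilanediyl)bis(oxy)]-5α-eudesm-6-ene
Product: 16 3α-(benzyloxy)-4β-hydroxy-5α-eudesman-6-one (3R,4R,5R,7S,10S), via fluorosilyl ether 15 (not isolated)
Conditions: HF·pyridine, pyridine/THF, 0 °C → rt
Reagents that add atoms: hydrogen fluoride (as HF·pyridine), F (fluorine stays only in 15)
Why: Fluoride cleaves the silyl enol ether and then the tertiary silyl ether; the enol should be protonated at C7 on the axial α face, which places the isopropyl group equatorial (7β, also the thermodynamic preference), and the non-basic medium avoids β-elimination of the 4-hydroxyl.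

Step 9
Reactants: 16 3α-(benzyloxy)-4β-hydroxy-5α-eudesman-6-one
Product: 17 3α-(benzyloxy)-5α-eudesmane-4β,6β-diol (3R,4R,5S,6R,7S,10S)
Conditions: NaBH4, MeOH, −20 → 0 °C
Reagents that add atoms: none
Why: Borohydride reduction of a hindered cyclohexanone: the β face of C6 is closed by the 1,3-diaxial C10 methyl and C4 hydroxyl, so hydride should arrive from the α face and give the axial 6β alcohol.

Step 10
Reactants: 17 3α-(benzyloxy)-5α-eudesmane-4β,6β-diol
Product: 18 3α-(benzyloxy)-4β-hydroxy-5α-eudesman-6β-yl benzoate (3R,4R,5S,6R,7S,10S)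
Conditions: BzCl, DMAP, pyridine, 40 °C
Reagents that add atoms: benzoyl chloride, O=C(Cl)c1ccccc1
Why: DMAP-catalysed acylation (nucleophilic catalysis) can take place only at the secondary 6β-hydroxyl, since the 4-hydroxyl is tertiary and O3 is benzylated.

Step 11
Reactants: 18 3α-(benzyloxy)-4β-hydroxy-5α-eudesman-6β-yl benzoate
Product: 19 (1R,2S,4aS,7R,8R,8aS)-7,8-dihydroxy-4a,8-dimethyl-2-(propan-2-yl)decahydronaphthalen-1-yl benzoate [3α,4β-dihydroxy-5α-eudesman-6β-yl benzoate, target]
Conditions: H2 (1 atm), Pd(OH)2/C, EtOAc, rt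
Reagents that add atoms: none
Why: Hydrogenolysis of the benzyl ether; the benzoate, the tertiary alcohol and the saturated skeleton should be inert and no stereocenter is touched.

**Compound list**

1 | methyl (2R)-oxirane-2-carboxylate | COC(=O)[C@H]1CO1 | starting material
2 | (2-methylprop-2-en-1-yl)magnesium chloride | C=C(C)C[Mg]Cl | starting material
3 | methyl (2R)-2-hydroxy-5-methylhex-5-enoate | C=C(C)CC[C@@H](O)C(=O)OC | intermediate
4 | methyl (2R)-2-(benzyloxy)-5-methylhex-5-enoate | C=C(C)CC[C@@H](OCc1ccccc1)C(=O)OC | intermediate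
5 | (2R)-2-(benzyloxy)-N-methoxy-N,5-dimethylhex-5-enamide | C=C(C)CC[C@@H](OCc1ccccc1)C(=O)N(C)OC | intermediate
6 | (3R)-3-(benzyloxy)-6-methylhept-6-en-2-one | C=C(C)CC[C@@H](OCc1ccccc1)C(C)=O | intermediate
7 | N-methoxy-N-methylacetamide | CC(=O)N(C)OC | starting material
8 | lithium enolate of N-methoxy-N-methylacetamide | [Li+].C=C([O-])N(C)OC | intermediate
9 | (3R,4R)-4-(benzyloxy)-3-hydroxy-N-methoxy-N,3,7-trimethyloct-7-enamide | C=C(C)CC[C@@H](OCc1ccccc1)[C@](C)(O)CC(=O)N(C)OC | intermediate
10 | 2-bromo-3-methylbut-1-ene | C=C(Br)C(C)C | starting material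
11 | (3-methylbut-1-en-2-yl)magnesium bromide | C=C([Mg]Br)C(C)C | intermediate
12 | (5R,6R)-6-(benzyloxy)-5-hydroxy-5,9-dimethyl-2-(propan-2-yl)deca-1,9-dien-3-one | C=C(C)CC[C@@H](OCc1ccccc1)[C@](C)(O)CC(=O)C(=C)C(C)C | intermediate
13 | (4R)-4-[(1R)-1-(benzyloxy)-4-methylpent-4-en-1-yl]-2,2-di-tert-butyl-4-methyl-6-(3-methylbut-1-en-2-yl)-4H-1,3,2-dioxasiline | C=C(C)CC[C@@H](OCc1ccccc1)[C@]1(C)O[Si](C(C)(C)C)(C(C)(C)C)OC(C(=C)C(C)C)=C1 | intermediate
14 | 3α-(benzyloxy)-4β,6-[(di-tert-butylsilanediyl)bis(oxy)]-5α-eudesm-6-ene (3R,4R,5S,10S) | CC(C)C=1CC[C@@]2(C)CC[C@@H](OCc4ccccc4)[C@](C)(O[Si]3(C(C)(C)C)C(C)(C)C)[C@@H]2C=1O3 | intermediate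
15 | 3α-(benzyloxy)-4β-[(di-tert-butylfluorosilyl)oxy]-5α-eudesman-6-one | CC(C)[C@@H]1CC[C@@]2(C)CC[C@@H](OCc3ccccc3)[C@](C)(O[Si](F)(C(C)(C)C)C(C)(C)C)[C@@H]2C1=O | intermediate
16 | 3α-(benzyloxy)-4β-hydroxy-5α-eudesman-6-one (3R,4R,5R,7S,10S) | CC(C)[C@@H]1CC[C@@]2(C)CC[C@@H](OCc3ccccc3)[C@](C)(O)[C@@H]2C1=O | intermediate
17 | 3α-(benzyloxy)-5α-eudesmane-4β,6β-diol (3R,4R,5S,6R,7S,10S) | CC(C)[C@@H]1CC[C@@]2(C)CC[C@@H](OCc3ccccc3)[C@](C)(O)[C@@H]2[C@@H]1O | intermediate
18 | 3α-(benzyloxy)-4β-hydroxy-5α-eudesman-6β-yl benzoate (3R,4R,5S,6R,7S,10S) | CC(C)[C@@H]1CC[C@@]2(C)CC[C@@H](OCc3ccccc3)[C@](C)(O)[C@@H]2[C@@H]1OC(=O)c1ccccc1 | intermediate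
19 | (1R,2S,4aS,7R,8R,8aS)-7,8-dihydroxy-4a,8-dimethyl-2-(propan-2-yl)decahydronaphthalen-1-yl benzoate | CC(C)[C@@H]1CC[C@@]2(C)CC[C@@H](O)[C@](C)(O)[C@@H]2[C@@H]1OC(=O)c1ccccc1 | target

**Totals**

Total step count: 11. Longest linear sequence: 11 steps (1 → 19).

**Steps most likely to fail, with fallbacks**

Step 7. The unactivated, 1,1-disubstituted dienophile may cyclise too slowly at temperatures the diene survives, or the reaction may leak through the endo-tether transition state to the cis-fused adduct with the wrong C10 configuration. The fallback activates the dienophile with a traceless formyl group and sets out from 12. Cross-metathesis of the isopropenyl group with crotonaldehyde (second-generation Ru catalyst, CH2Cl2, 40 °C) should give (2E,6R,7R)-6-(benzyloxy)-7-hydroxy-3,7-dimethyl-9-oxo-10-(propan-2-yl)undeca-2,10-dienal F1. Silylene formation as in step 6 should give (2E,6R)-6-(benzyloxy)-6-[(4R)-2,2-di-tert-butyl-4-methyl-6-(3-methylbut-1-en-2-yl)-4H-1,3,2-dioxasilin-4-yl]-3-methylhex-2-enal F2. The intramolecular Diels–Alder reaction should then run at 80–110 °C. The nucleophilic diene terminus C5 now meets the β-carbon C10 of the enal, and the endo formyl group (cis to the C10 methyl) enforces the trans fusion, to give 3α-(benzyloxy)-4β,6-[(di-tert-butylsilanediyl)bis(oxy)]-9β-formyl-5α-eudesm-6-ene F3. Tsuji–Wilkinson decarbonylation (RhCl(PPh3)3, PhCN, 130 °C) removes the formyl group and comes back to the route at 14.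

Step 6. Ring closure to the cyclic silyl enol ether may stall at the hindered mono-silylated tertiary ether, or the tertiary aldol may fragment or cyclise (retro-aldol, oxa-Michael) under the amine base. The fallback uses acyclic protection, with facial control by allylic strain instead of a ring, and sets out from 12. Et3SiOTf/Et3N (CH2Cl2, −78 → 0 °C) should give (3Z,5R,6R)-6-(benzyloxy)-5,9-dimethyl-2-(propan-2-yl)-3,5-bis[(triethylsilyl)oxy]deca-1,3,9-triene F4, in which the Z enol geometry and the in-plane C4–O bond are favoured by A(1,3) strain alone. Thermal cyclisation as in step 7 should give 3α-(benzyloxy)-4β,6-bis[(triethylsilyl)oxy]-5α-eudesm-6-ene F5. HF·pyridine as in step 8 comes back to the route at 16.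

Step 4. Chelation control may erode with an enolate nucleophile (competition from the open transition state), or the enolate may deprotonate the methyl ketone. The fallback uses a non-enolate organomagnesium addition followed by oxidation-state adjustment and sets out from 6. (1,3-Dioxolan-2-ylmethyl)magnesium bromide in THF at −78 °C, which adds through the five-membered magnesium chelate, should give (2R,3R)-3-(benzyloxy)-1-(1,3-dioxolan-2-yl)-2,6-dimethylhept-6-en-2-ol F6. Mild acetal hydrolysis (PPTS, acetone/H2O) should give (3R,4R)-4-(benzyloxy)-3-hydroxy-3,7-dimethyloct-7-enal F7. Addition of Grignard reagent 11 should give (5R,6R)-6-(benzyloxy)-5,9-dimethyl-2-(propan-2-yl)deca-1,9-diene-3,5-diol F8 as either C3 epimer. Dess–Martin oxidation of the secondary allylic hydroxyl comes back to the route at 12.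

Further compounds
F1 | step 7 | (2E,6R,7R)-6-(benzyloxy)-7-hydroxy-3,7-dimethyl-9-oxo-10-(propan-2-yl)undeca-2,10-dienal | O=C/C=C(\C)CC[C@@H](OCc1ccccc1)[C@](C)(O)CC(=O)C(=C)C(C)C
F2 | step 7 | (2E,6R)-6-(benzyloxy)-6-[(4R)-2,2-di-tert-butyl-4-methyl-6-(3-methylbut-1-en-2-yl)-4H-1,3,2-dioxasilin-4-yl]-3-methylhex-2-enal | O=C/C=C(\C)CC[C@@H](OCc1ccccc1)[C@]1(C)O[Si](C(C)(C)C)(C(C)(C)C)OC(C(=C)C(C)C)=C1
F3 | step 7 | 3α-(benzyloxy)-4β,6-[(di-tert-butylsilanediyl)bis(oxy)]-9β-formyl-5α-eudesm-6-ene | CC(C)C=1C[C@H](C=O)[C@@]2(C)CC[C@@H](OCc4ccccc4)[C@](C)(O[Si]3(C(C)(C)C)C(C)(C)C)[C@@H]2C=1O3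
F4 | step 6 | (3Z,5R,6R)-6-(benzyloxy)-5,9-dimethyl-2-(propan-2-yl)-3,5-bis[(triethylsilyl)oxy]deca-1,3,9-triene | C=C(C)CC[C@@H](OCc1ccccc1)[C@](C)(O[Si](CC)(CC)CC)/C=C(\O[Si](CC)(CC)CC)C(=C)C(C)C
F5 | step 6 | 3α-(benzyloxy)-4β,6-bis[(triethylsilyl)oxy]-5α-eudesm-6-ene | CC(C)C=1CC[C@@]2(C)CC[C@@H](OCc3ccccc3)[C@](C)(O[Si](CC)(CC)CC)[C@@H]2C=1O[Si](CC)(CC)CC
F6 | step 4 | (2R,3R)-3-(benzyloxy)-1-(1,3-dioxolan-2-yl)-2,6-dimethylhept-6-en-2-ol | C=C(C)CC[C@@H](OCc1ccccc1)[C@](C)(O)CC1OCCO1
F7 | step 4 | (3R,4R)-4-(benzyloxy)-3-hydroxy-3,7-dimethyloct-7-enal | C=C(C)CC[C@@H](OCc1ccccc1)[C@](C)(O)CC=O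
F8 | step 4 | (5R,6R)-6-(benzyloxy)-5,9-dimethyl-2-(propan-2-yl)deca-1,9-diene-3,5-diol | C=C(C)CC[C@@H](OCc1ccccc1)[C@](C)(O)CC(O)C(=C)C(C)C
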